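**Retrosynthetic overview**
1. Target ⇒ side-chain C7' aldehyde + Z-selective phosphonate olefination (acid-end alkene made last); the aldehyde ⇒ allylic bromide + cyanomethyl anion; the (E)-alkene ⇒ stabilized-ylide Wittig on a chroman-2-propanal.
2. Chroman-2-propanal ⇒ (S)-chroman-2-carboxylate (its ester carbon is the first side-chain carbon) by reduction, two-carbon Wittig and hydrogenation.
3. The pyran ring of the chroman is the only ring formed (the benzene ring is bought); it is closed by C(aryl)–O coupling of the tertiary alcohol onto an ortho-bromide, after the stereocentre exists.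
4. The tertiary carbinol ⇒ aryl methyl ketone enolsilane + methyl pyruvate: a catalytic enantioselective Mukaiyama aldol forms the C2–C3 bond and the only stereocentre (key fragment union).
5. Aryl ketone ⇒ 3-bromo-5-methylphenol by O-benzylation, para-iodination and iodine–magnesium exchange/acylation.

Assumption: the SMILES is read as 2R at the chroman carbon, Z at the acid-end alkene and E at the inner alkene; "chroman" means 3,4-dihydro-2H-chromene, and (S,S)-t-Bu-box is 2,2'-(propane-2,2-diyl)bis[(4S)-4-tert-butyl-4,5-dihydro-1,3-oxazole].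

**Route**

Step 1
Reactants: 1 3-bromo-5-methylphenol
Product: 2 benzyl 3-bromo-5-methylphenyl ether
Conditions: BnBr (1.1 equiv), K2CO3, acetone, reflux
Reagents that add atoms: benzyl bromide, BrCc1ccccc1
Why: Williamson ether synthesis (SN2 of the phenoxide on benzyl bromide) gives a benzyl ether that withstands the organomagnesium, Lewis-acid, silane–TFA and palladium steps ahead.

Step 2
Reactants: 2 benzyl 3-bromo-5-methylphenyl ether
Product: 3 benzyl 3-bromo-4-iodo-5-methylphenyl ether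
Conditions: NIS (1.05 equiv), TFA (0.3 equiv), MeCN, 0 °C → rt, dark
Reagents that add atoms: N-iodosuccinimide, O=C1CCC(=O)N1I
Why: Electrophilic aromatic iodination in MeCN goes para to the alkoxy group (as for 3,5-disubstituted anisoles), which places iodine between Br and CH3.

Step 3
Reactants: 3 benzyl 3-bromo-4-iodo-5-methylphenyl ether
Product: 5 4'-(benzyloxy)-2'-bromo-6'-methylacetophenone, via arylmagnesium chloride 4 (not isolated)
Conditions: i-PrMgCl·LiCl (1.1 equiv), THF, −20 °C; then MeC(O)N(OMe)Me (1.5 equiv), −20 °C → rt; aq. NH4Cl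
Reagents that add atoms: N-methoxy-N-methylacetamide, CC(=O)N(C)OC
Why: Iodine–magnesium exchange is much faster at C–I than at C–Br, and in this Weinreb ketone synthesis the amide takes up only one aryl group, so the methyl ketone is released only on work-up.

Step 4
Reactants: 5 4'-(benzyloxy)-2'-bromo-6'-methylacetophenone
Product: 6 {1-[4-(benzyloxy)-2-bromo-6-methylphenyl]ethenyloxy}trimethylsilane
Conditions: TMSOTf (1.2 equiv), Et3N (1.5 equiv), CH2Cl2, 0 °C
Reagents that add atoms: trimethylsilyl trifluoromethanesulfonate, C[Si](C)(C)OS(=O)(=O)C(F)(F)F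
Why: Soft enolization (silyl enol ether formation) at the only enolizable position, the acetyl CH3.

Step 5
Reactants: 6 {1-[4-(benzyloxy)-2-bromo-6-methylphenyl]ethenyloxy}trimethylsilane; 7 methyl pyruvate (1.5 equiv)
Product: 9 methyl (2S)-4-[4-(benzyloxy)-2-bromo-6-methylphenyl]-2-hydroxy-2-methyl-4-oxobutanoate, via O-trimethylsilyl aldol adduct 8 (not isolated)
Conditions: Cu(OTf)2 (10 mol %), (S,S)-t-Bu-box (11 mol %), THF, −78 °C; then 1 M HCl, THF, rt
Reagents that add atoms: none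
Why: Evans-type catalytic enantioselective Mukaiyama aldol: pyruvate binds through both carbonyls to the square-planar divalent copper centre of [Cu((S,S)-t-Bu-box)](OTf)2, the tert-butyl group blocks the re face, and the enolsilane adds to the si face to give the (S)-carbinol (typically 93–99% ee for this reaction class), which becomes C2 of the target.

Step 6
Reactants: 9 methyl (2S)-4-[4-(benzyloxy)-2-bromo-6-methylphenyl]-2-hydroxy-2-methyl-4-oxobutanoate
Product: 10 methyl (2S)-4-[4-(benzyloxy)-2-bromo-6-methylphenyl]-2-hydroxy-2-methylbutanoate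
Conditions: Et3SiH (4 equiv), TFA–CH2Cl2 (1:1), 0 °C → rt
Reagents that add atoms: none
Why: Ionic hydrogenation: the protonated aryl ketone and then the para-alkoxy-stabilized benzylic cation each take hydride from Et3SiH, while the tertiary α-hydroxy ester cannot ionize, so C2 is untouched and the retro-aldol-prone β-hydroxy ketone is removed before any base is used.

Step 7
Reactants: 10 methyl (2S)-4-[4-(benzyloxy)-2-bromo-6-methylphenyl]-2-hydroxy-2-methylbutanoate
Product: 11 methyl (2S)-7-(benzyloxy)-2,5-dimethylchroman-2-carboxylate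
Conditions: Pd(OAc)2 (3 mol %), 2-(di-tert-butylphosphino)-1,1'-binaphthyl (4 mol %), Cs2CO3 (1.5 equiv), toluene, 80 °C
Reagents that add atoms: none
Why: Buchwald-type intramolecular C–O coupling (oxidative addition of C–Br to zerovalent palladium, alkoxide binding, reductive elimination driven by the bulky phosphine) closes the six-membered ring; the tertiary alkoxide has no hydrogen on the carbinol carbon and its C–O bond is never broken, so configuration is retained.

Step 8
Reactants: 11 methyl (2S)-7-(benzyloxy)-2,5-dimethylchroman-2-carboxylate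
Product: 12 (2S)-7-(benzyloxy)-2,5-dimethylchroman-2-carbaldehyde
Conditions: i-Bu2AlH (1.1 equiv), CH2Cl2, −78 °C; MeOH, then aq. KNaC4H4O6 (potassium sodium tartrate)
Reagents that add atoms: none
Why: Low-temperature partial reduction of an α-aryloxy ester stops at the aldehyde stage, and the aldehyde has no α-hydrogen, so it cannot epimerize.

Step 9
Reactants: 12 (2S)-7-(benzyloxy)-2,5-dimethylchroman-2-carbaldehyde
Product: 13 ethyl (2E)-3-[(2S)-7-(benzyloxy)-2,5-dimethylchroman-2-yl]prop-2-enoate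
Conditions: Ph3P=CHCO2Et (1.5 equiv), toluene, 90 °C
Reagents that add atoms: ethyl (triphenylphosphoranylidene)acetate, CCOC(=O)C=P(c1ccccc1)(c1ccccc1)c1ccccc1
Why: Wittig olefination with a stabilized ylide adds the next two side-chain carbons under neutral conditions; the alkene geometry does not matter because this double bond is hydrogenated next.

Step 10
Reactants: 13 ethyl (2E)-3-[(2S)-7-(benzyloxy)-2,5-dimethylchroman-2-yl]prop-2-enoate
Product: 14 ethyl 3-[(2S)-7-hydroxy-2,5-dimethylchroman-2-yl]propanoate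
Conditions: H2 (1 atm), 10% Pd/C, EtOAc–EtOH, rt
Reagents that add atoms: none
Why: Catalytic hydrogenation saturates the enoate and hydrogenolyses the benzyl ether in one operation, before any alkene that must be kept is present.

Step 11
Reactants: 14 ethyl 3-[(2S)-7-hydroxy-2,5-dimethylchroman-2-yl]propanoate
Product: 15 ethyl 3-[(2S)-7-{[tert-butyl(dimethyl)silyl]oxy}-2,5-dimethylchroman-2-yl]propanoate
Conditions: TBSCl (1.2 equiv), imidazole (2.5 equiv), DMF, rt
Reagents that add atoms: tert-butyldimethylsilyl chloride, CC(C)(C)[Si](C)(C)Cl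
Why: Silylation of the phenol gives an aryl silyl ether that tolerates the hydride, ylide, Appel and carbanion steps and is removed by hydroxide at the end.

Step 12
Reactants: 15 ethyl 3-[(2S)-7-{[tert-butyl(dimethyl)silyl]oxy}-2,5-dimethylchroman-2-yl]propanoate
Product: 16 3-[(2S)-7-{[tert-butyl(dimethyl)silyl]oxy}-2,5-dimethylchroman-2-yl]propanal
Conditions: i-Bu2AlH (1.05 equiv), CH2Cl2, −78 °C; MeOH, then aq. KNaC4H4O6
Reagents that add atoms: none
Why: Partial reduction of the ester at −78 °C gives the aldehyde needed for the next olefination.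

Step 13
Reactants: 16 3-[(2S)-7-{[tert-butyl(dimethyl)silyl]oxy}-2,5-dimethylchroman-2-yl]propanal
Product: 17 ethyl (2E)-5-[(2R)-7-{[tert-butyl(dimethyl)silyl]oxy}-2,5-dimethylchroman-2-yl]-2-methylpent-2-enoate
Conditions: Ph3P=C(Me)CO2Et (1.3 equiv), CH2Cl2, rt → 40 °C
Reagents that add atoms: ethyl 2-(triphenylphosphoranylidene)propanoate, CCOC(=O)C(C)=P(c1ccccc1)(c1ccccc1)c1ccccc1
Why: Wittig reaction of an α-methyl stabilized ylide with an unhindered aldehyde gives the (E)-trisubstituted enoate (typically ≥ 95:5), which sets the inner alkene geometry; the C2 descriptor changes from S to R by CIP priority only.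

Step 14
Reactants: 17 ethyl (2E)-5-[(2R)-7-{[tert-butyl(dimethyl)silyl]oxy}-2,5-dimethylchroman-2-yl]-2-methylpent-2-enoate
Product: 18 (2E)-5-[(2R)-7-{[tert-butyl(dimethyl)silyl]oxy}-2,5-dimethylchroman-2-yl]-2-methylpent-2-en-1-ol
Conditions: i-Bu2AlH (2.5 equiv), CH2Cl2, −78 → 0 °C; aq. KNaC4H4O6
Reagents that add atoms: none
Why: 1,2-Reduction of the enoate gives the allylic alcohol without touching the alkene geometry.

Step 15
Reactants: 18 (2E)-5-[(2R)-7-{[tert-butyl(dimethyl)silyl]oxy}-2,5-dimethylchroman-2-yl]-2-methylpent-2-en-1-ol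
Product: 19 {[(2R)-2-[(3E)-5-bromo-4-methylpent-3-en-1-yl]-2,5-dimethylchroman-7-yl]oxy}(tert-butyl)dimethylsilane
Conditions: CBr4 (1.3 equiv), PPh3 (1.4 equiv), CH2Cl2, 0 °C
Reagents that add atoms: carbon tetrabromide, BrC(Br)(Br)Br
Why: The Appel reaction converts the primary allylic alcohol to the bromide under neutral conditions by SN2 at the primary carbon, without allylic transposition or E/Z scrambling.

Step 16
Reactants: 19 {[(2R)-2-[(3E)-5-bromo-4-methylpent-3-en-1-yl]-2,5-dimethylchroman-7-yl]oxy}(tert-butyl)dimethylsilane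
Product: 20 (4E)-7-[(2R)-7-{[tert-butyl(dimethyl)silyl]oxy}-2,5-dimethylchroman-2-yl]-4-methylhept-4-enenitrile
Conditions: MeCN (5 equiv), n-BuLi (4.5 equiv), THF, −78 °C; then 19, −78 → −40 °C
Reagents that add atoms: acetonitrile, CC#N
Why: SN2 alkylation of lithiated acetonitrile by the primary allylic bromide adds two carbons at the aldehyde oxidation level, and the excess of nucleophile suppresses dialkylation.

Step 17
Reactants: 20 (4E)-7-[(2R)-7-{[tert-butyl(dimethyl)silyl]oxy}-2,5-dimethylchroman-2-yl]-4-methylhept-4-enenitrile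
Product: 22 (4E)-7-[(2R)-7-{[tert-butyl(dimethyl)silyl]oxy}-2,5-dimethylchroman-2-yl]-4-methylhept-4-enal, via N-diisobutylaluminyl imine 21 (not isolated)
Conditions: i-Bu2AlH (1.3 equiv), toluene, −78 °C; then 10% aq. tartaric acid, 0 °C
Reagents that add atoms: water, O
Why: The hydride adds once to the nitrile and the resulting N-aluminyl imine is hydrolysed only on work-up, so nitrile-to-aldehyde reduction cannot over-reduce.

Step 18
Reactants: 22 (4E)-7-[(2R)-7-{[tert-butyl(dimethyl)silyl]oxy}-2,5-dimethylchroman-2-yl]-4-methylhept-4-enal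
Product: 23 ethyl (2Z,6E)-9-[(2R)-7-{[tert-butyl(dimethyl)silyl]oxy}-2,5-dimethylchroman-2-yl]-2,6-dimethylnona-2,6-dienoate
Conditions: (CF3CH2O)2P(O)CH(Me)CO2Et (1.5 equiv), KN(SiMe3)2 (1.4 equiv), 18-crown-6 (3 equiv), THF, −78 °C
Reagents that add atoms: ethyl 2-[bis(2,2,2-trifluoroethoxy)phosphoryl]propanoate, CCOC(=O)C(C)P(=O)(OCC(F)(F)F)OCC(F)(F)F
Why: Still–Gennari modification of the Horner–Wadsworth–Emmons reaction: the electron-poor phosphonate with a dissociated potassium counter-ion eliminates under kinetic control and gives the (Z)-2-methyl enoate.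

Step 19
Reactants: 23 ethyl (2Z,6E)-9-[(2R)-7-{[tert-butyl(dimethyl)silyl]oxy}-2,5-dimethylchroman-2-yl]-2,6-dimethylnona-2,6-dienoate
Product: 25 (2Z,6E)-9-[(2R)-7-hydroxy-2,5-dimethylchroman-2-yl]-2,6-dimethylnona-2,6-dienoic acid (CNP0244790.1), via desilylated ethyl ester 24 (not isolated)
Conditions: LiOH·H2O (10 equiv), THF–MeOH–H2O (3:1:1), rt → 45 °C; then 1 M HCl to pH 3
Reagents that add atoms: lithium hydroxide, [Li+].[OH-]
Why: Hydroxide first cleaves the aryl silyl ether at silicon and then saponifies the hindered ester by acyl substitution, conditions that leave both alkenes and the quaternary C2 untouched.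

**Compound list**
1 | 3-bromo-5-methylphenol | Cc1cc(O)cc(Br)c1 | starting material
2 | benzyl 3-bromo-5-methylphenyl ether | Cc1cc(Br)cc(OCc2ccccc2)c1 | intermediate
3 | benzyl 3-bromo-4-iodo-5-methylphenyl ether | Cc1cc(OCc2ccccc2)cc(Br)c1I | intermediate
4 | [4-(benzyloxy)-2-bromo-6-methylphenyl]magnesium chloride | Cc1cc(OCc2ccccc2)cc(Br)c1[Mg]Cl | intermediate
5 | 4'-(benzyloxy)-2'-bromo-6'-methylacetophenone | CC(=O)c1c(C)cc(OCc2ccccc2)cc1Br | intermediate
6 | {1-[4-(benzyloxy)-2-bromo-6-methylphenyl]ethenyloxy}trimethylsilane | C=C(O[Si](C)(C)C)c1c(C)cc(OCc2ccccc2)cc1Br | intermediate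
7 | methyl pyruvate (methyl 2-oxopropanoate) | CC(=O)C(=O)OC | starting material
8 | methyl (2S)-4-[4-(benzyloxy)-2-bromo-6-methylphenyl]-2-methyl-4-oxo-2-[(trimethylsilyl)oxy]butanoate | COC(=O)[C@@](C)(O[Si](C)(C)C)CC(=O)c1c(C)cc(OCc2ccccc2)cc1Br | intermediate
9 | methyl (2S)-4-[4-(benzyloxy)-2-bromo-6-methylphenyl]-2-hydroxy-2-methyl-4-oxobutanoate | COC(=O)[C@@](C)(O)CC(=O)c1c(C)cc(OCc2ccccc2)cc1Br | intermediate
10 | methyl (2S)-4-[4-(benzyloxy)-2-bromo-6-methylphenyl]-2-hydroxy-2-methylbutanoate | COC(=O)[C@@](C)(O)CCc1c(C)cc(OCc2ccccc2)cc1Br | intermediate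
11 | methyl (2S)-7-(benzyloxy)-2,5-dimethylchroman-2-carboxylate | COC(=O)[C@]1(C)CCc2c(C)cc(OCc3ccccc3)cc2O1 | intermediate
12 | (2S)-7-(benzyloxy)-2,5-dimethylchroman-2-carbaldehyde | O=C[C@]1(C)CCc2c(C)cc(OCc3ccccc3)cc2O1 | intermediate
13 | ethyl (2E)-3-[(2S)-7-(benzyloxy)-2,5-dimethylchroman-2-yl]prop-2-enoate | CCOC(=O)/C=C/[C@]1(C)CCc2c(C)cc(OCc3ccccc3)cc2O1 | intermediate
14 | ethyl 3-[(2S)-7-hydroxy-2,5-dimethylchroman-2-yl]propanoate | CCOC(=O)CC[C@]1(C)CCc2c(C)cc(O)cc2O1 | intermediate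
15 | ethyl 3-[(2S)-7-{[tert-butyl(dimethyl)silyl]oxy}-2,5-dimethylchroman-2-yl]propanoate | CCOC(=O)CC[C@]1(C)CCc2c(C)cc(O[Si](C)(C)C(C)(C)C)cc2O1 | intermediate
16 | 3-[(2S)-7-{[tert-butyl(dimethyl)silyl]oxy}-2,5-dimethylchroman-2-yl]propanal | O=CCC[C@]1(C)CCc2c(C)cc(O[Si](C)(C)C(C)(C)C)cc2O1 | intermediate
17 | ethyl (2E)-5-[(2R)-7-{[tert-butyl(dimethyl)silyl]oxy}-2,5-dimethylchroman-2-yl]-2-methylpent-2-enoate | CCOC(=O)/C(C)=C/CC[C@]1(C)CCc2c(C)cc(O[Si](C)(C)C(C)(C)C)cc2O1 | intermediate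
18 | (2E)-5-[(2R)-7-{[tert-butyl(dimethyl)silyl]oxy}-2,5-dimethylchroman-2-yl]-2-methylpent-2-en-1-ol | OC/C(C)=C/CC[C@]1(C)CCc2c(C)cc(O[Si](C)(C)C(C)(C)C)cc2O1 | intermediate
19 | {[(2R)-2-[(3E)-5-bromo-4-methylpent-3-en-1-yl]-2,5-dimethylchroman-7-yl]oxy}(tert-butyl)dimethylsilane | BrC/C(C)=C/CC[C@]1(C)CCc2c(C)cc(O[Si](C)(C)C(C)(C)C)cc2O1 | intermediate
20 | (4E)-7-[(2R)-7-{[tert-butyl(dimethyl)silyl]oxy}-2,5-dimethylchroman-2-yl]-4-methylhept-4-enenitrile | N#CCC/C(C)=C/CC[C@]1(C)CCc2c(C)cc(O[Si](C)(C)C(C)(C)C)cc2O1 | intermediate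
21 | N-(diisobutylaluminyl) imine of aldehyde 22 | CC(C)C[Al](CC(C)C)N=CCC/C(C)=C/CC[C@]1(C)CCc2c(C)cc(O[Si](C)(C)C(C)(C)C)cc2O1 | intermediate
22 | (4E)-7-[(2R)-7-{[tert-butyl(dimethyl)silyl]oxy}-2,5-dimethylchroman-2-yl]-4-methylhept-4-enal | O=CCC/C(C)=C/CC[C@]1(C)CCc2c(C)cc(O[Si](C)(C)C(C)(C)C)cc2O1 | intermediate
23 | ethyl (2Z,6E)-9-[(2R)-7-{[tert-butyl(dimethyl)silyl]oxy}-2,5-dimethylchroman-2-yl]-2,6-dimethylnona-2,6-dienoate | CCOC(=O)/C(C)=C\CC/C(C)=C/CC[C@]1(C)CCc2c(C)cc(O[Si](C)(C)C(C)(C)C)cc2O1 | intermediate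
24 | ethyl (2Z,6E)-9-[(2R)-7-hydroxy-2,5-dimethylchroman-2-yl]-2,6-dimethylnona-2,6-dienoate | CCOC(=O)/C(C)=C\CC/C(C)=C/CC[C@]1(C)CCc2c(C)cc(O)cc2O1 | intermediate
25 | (2Z,6E)-9-[(2R)-7-hydroxy-2,5-dimethylchroman-2-yl]-2,6-dimethylnona-2,6-dienoic acid | C/C(=C/CC/C(C)=C/CC[C@]1(C)CCc2c(C)cc(O)cc2O1)C(=O)O | target

**Totals**
Total steps: 19. Longest linear sequence: 19 steps (1 → 25); methyl pyruvate 7 is bought and enters at step 5.

**Three steps most likely to fail, each with one fallback**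

Step 5 (aldol with a di-ortho-substituted aryl enolsilane; conversion or ee may be low). The fallback sets out from methyl pyruvate 7, takes its aryl part from Grignard 4, and comes back at 8. The same copper–box aldol is run on 7 with 1-(ethylsulfanyl)-1-[(trimethylsilyl)oxy]ethene, the best-behaved nucleophile class for this catalyst. Non-acidic work-up gives methyl (2S)-4-(ethylsulfanyl)-2-methyl-4-oxo-2-[(trimethylsilyl)oxy]butanoate F1. Grignard 4 (made as in step 3) is transmetalated with ZnCl2 to [4-(benzyloxy)-2-bromo-6-methylphenyl]zinc chloride F2. F1 and F2 are joined by a Fukuyama thioester–organozinc ketone synthesis (PdCl2(PPh3)2, THF–toluene, rt), which gives silyl ether 8. The 1 M HCl treatment of step 5 then gives 9.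

Step 6 (ionic hydrogenation of a hindered ketone; possible stalling at the benzylic alcohol or lactone, or wear on the benzyl ether). The fallback sets out from 9 and comes back at 10. NaBH4 (MeOH, −20 °C), then TsOH (cat.), closes the γ-hydroxy ester to (3S)-5-[4-(benzyloxy)-2-bromo-6-methylphenyl]-3-hydroxy-3-methyloxolan-2-one F3 (both C5 epimers are used). Et3SiH/BF3·OEt2 (CH2Cl2, 0 °C) opens the benzylic lactone C–O bond reductively to (2S)-4-[4-(benzyloxy)-2-bromo-6-methylphenyl]-2-hydroxy-2-methylbutanoic acid F4. Me3SiCHN2 (MeOH–toluene) re-esterifies F4 to 10.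

Step 7 (palladium C–O coupling of a tertiary α-hydroxy ester; the poorly nucleophilic alkoxide may not couple). The fallback sets out from 10 and comes back at 12. LiBH4 (THF) reduces the ester to (2S)-4-[4-(benzyloxy)-2-bromo-6-methylphenyl]-2-methylbutane-1,2-diol F5. TBSCl/imidazole masks the primary hydroxyl as (2S)-4-[4-(benzyloxy)-2-bromo-6-methylphenyl]-1-{[tert-butyl(dimethyl)silyl]oxy}-2-methylbutan-2-ol F6. The now plain tertiary alcohol is cyclized with copper iodide CuI (10 mol %), 3,4,7,8-tetramethyl-1,10-phenanthroline and Cs2CO3 in toluene at 110 °C to {[(2S)-7-(benzyloxy)-2,5-dimethylchroman-2-yl]methoxy}(tert-butyl)dimethylsilane F7. TBAF gives [(2S)-7-(benzyloxy)-2,5-dimethylchroman-2-yl]methanol F8, and Dess–Martin periodinane oxidation gives aldehyde 12.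

**Further compounds**
F1 | step 5 | methyl (2S)-4-(ethylsulfanyl)-2-methyl-4-oxo-2-[(trimethylsilyl)oxy]butanoate | COC(=O)[C@@](C)(O[Si](C)(C)C)CC(=O)SCC
F2 | step 5 | [4-(benzyloxy)-2-bromo-6-methylphenyl]zinc chloride | Cc1cc(OCc2ccccc2)cc(Br)c1[Zn]Cl
F3 | step 6 | (3S)-5-[4-(benzyloxy)-2-bromo-6-methylphenyl]-3-hydroxy-3-methyloxolan-2-one | C[C@]1(O)CC(c2c(C)cc(OCc3ccccc3)cc2Br)OC1=O
F4 | step 6 | (2S)-4-[4-(benzyloxy)-2-bromo-6-methylphenyl]-2-hydroxy-2-methylbutanoic acid | OC(=O)[C@@](C)(O)CCc1c(C)cc(OCc2ccccc2)cc1Br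
F5 | step 7 | (2S)-4-[4-(benzyloxy)-2-bromo-6-methylphenyl]-2-methylbutane-1,2-diol | OC[C@@](C)(O)CCc1c(C)cc(OCc2ccccc2)cc1Br
F6 | step 7 | (2S)-4-[4-(benzyloxy)-2-bromo-6-methylphenyl]-1-{[tert-butyl(dimethyl)silyl]oxy}-2-methylbutan-2-ol | CC(C)(C)[Si](C)(C)OC[C@@](C)(O)CCc1c(C)cc(OCc2ccccc2)cc1Br
F7 | step 7 | {[(2S)-7-(benzyloxy)-2,5-dimethylchroman-2-yl]methoxy}(tert-butyl)dimethylsilane | CC(C)(C)[Si](C)(C)OC[C@]1(C)CCc2c(C)cc(OCc3ccccc3)cc2O1
F8 | step 7 | [(2S)-7-(benzyloxy)-2,5-dimethylchroman-2-yl]methanol | OC[C@]1(C)CCc2c(C)cc(OCc3ccccc3)cc2O1
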